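## Retrosynthetic overview

- The strategy rests on ring C: C3 (the enol C–OH) and C4 (the C=O) of the γ-pyranone are neighbouring carbonyl-level carbons, so the flavonol is the enol of a 2-arylchroman-3,4-dione. The C3–C4 bond is cut with polarity reversal, back to a dialdehyde whose one formyl group acts as an acyl anion under carbene catalysis.
- The 1,1-dimethylallyl group at C8 is disconnected last, to the 7-O-prenyl ether (aromatic Claisen shift); the MOM ethers at O5 and O3' are removed at the very end.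
- The dialdehyde comes from an α-aryloxy arylacetate by reduction and double oxidation; its O1–C2 bond is made by Mitsunobu etherification of an A-ring salicylaldehyde with a B-ring mandelate.
- The A-ring piece comes from 2,4,6-trihydroxybenzaldehyde (4-O-prenyl, 2-O-MOM). The B-ring piece comes from 3,4-dihydroxybenzaldehyde by propargyl ether formation, chromene closure and one-carbon homologation.
- Ring order: the benzene rings A and B are bought; the pyran on ring B closes in step 5 and ring C closes in step 11.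

Key step: step 11

Remark: Broussonol A has no stereocentre, so no enantiomer has to be controlled; the stereocentres of intermediates 11–18 and 20 are racemic and vanish on the way.

## Route

Step 1
Reactants: 1 2,4,6-trihydroxybenzaldehyde; 2 prenyl bromide
Product: 3 2,6-dihydroxy-4-[(3-methylbut-2-en-1-yl)oxy]benzaldehyde
Conditions: K2CO3 (1.0 equiv), acetone, 0 °C → rt
Reagents that add atoms: none
Why: Williamson O-alkylation, in which the 4-OH (para to the formyl group and not held in a hydrogen bond to it) is the most acidic hydroxyl and is the one ionised by one equivalent of carbonate.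

Step 2
Reactants: 3 2,6-dihydroxy-4-[(3-methylbut-2-en-1-yl)oxy]benzaldehyde
Product: 4 2-hydroxy-6-(methoxymethoxy)-4-[(3-methylbut-2-en-1-yl)oxy]benzaldehyde
Conditions: MOMCl (1.1 equiv), i-Pr2NEt, CH2Cl2, 0 °C
Reagents that add atoms: chloromethyl methyl ether, COCCl
Why: MOM ether formation on one of the two equivalent ortho hydroxyls, after which the remaining hydroxyl is locked in a strong hydrogen bond to the aldehyde and should resist a second alkylation under amine base.

Step 3
Reactants: 5 3,4-dihydroxybenzaldehyde; 6 3-chloro-3-methylbut-1-yne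
Product: 7 3-hydroxy-4-[(2-methylbut-3-yn-2-yl)oxy]benzaldehyde
Conditions: DBU (1.1 equiv), CuCl2·2H2O (1 mol%), MeCN, 0 °C → rt, under Ar
Reagents that add atoms: none
Why: Copper-catalysed propargylic etherification, in which one equivalent of DBU ionises only the more acidic 4-OH (para to CHO) and this phenoxide captures the copper-activated tertiary propargylic electrophile.

Step 4
Reactants: 7 3-hydroxy-4-[(2-methylbut-3-yn-2-yl)oxy]benzaldehyde
Product: 8 3-(methoxymethoxy)-4-[(2-methylbut-3-yn-2-yl)oxy]benzaldehyde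
Conditions: MOMCl, i-Pr2NEt, CH2Cl2, 0 °C → rt
Reagents that add atoms: chloromethyl methyl ether, COCCl
Why: Standard MOM protection of the only remaining phenol.

Step 5
Reactants: 8 3-(methoxymethoxy)-4-[(2-methylbut-3-yn-2-yl)oxy]benzaldehyde
Product: 10 8-(methoxymethoxy)-2,2-dimethyl-2H-chromene-6-carbaldehyde, via ortho-allenylphenol 9 (not isolated)
Conditions: PhNEt2, 190 °C
Reagents that add atoms: none
Why: Aryl propargyl ether Claisen rearrangement to C5, the only free ortho carbon, gives allenyl phenol 9, which closes to the 2H-chromene by 1,5-hydrogen shift and oxa-6π-electrocyclisation.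

Step 6
Reactants: 10 8-(methoxymethoxy)-2,2-dimethyl-2H-chromene-6-carbaldehyde
Product: 12 2-hydroxy-2-[8-(methoxymethoxy)-2,2-dimethyl-2H-chromen-6-yl]acetic acid (racemic), via tribromomethyl carbinol 11 (not isolated)
Conditions: CHBr3, KOH, LiCl, 1,4-dioxane/H2O, 0–5 °C; then aq. KHSO4 to pH 3, 0 °C
Reagents that add atoms: bromoform, BrC(Br)Br; potassium hydroxide, [K+].[OH-]
Why: Tribromomethyl anion adds to the aldehyde and carbinol 11 is converted by hydroxide into the α-hydroxy acid (Jocic–Reeve reaction), under basic conditions that leave the MOM ether and the chromene untouched; the new carbinol centre is racemic and needs no control.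

Step 7
Reactants: 12 2-hydroxy-2-[8-(methoxymethoxy)-2,2-dimethyl-2H-chromen-6-yl]acetic acid
Product: 13 methyl 2-hydroxy-2-[8-(methoxymethoxy)-2,2-dimethyl-2H-chromen-6-yl]acetate (racemic)
Conditions: MeI, KHCO3, DMF, rt
Reagents that add atoms: iodomethane, CI
Why: SN2 alkylation of the carboxylate, with hydrogen carbonate too weak a base to ionise the secondary alcohol.

Step 8
Reactants: 4 2-hydroxy-6-(methoxymethoxy)-4-[(3-methylbut-2-en-1-yl)oxy]benzaldehyde; 13 methyl 2-hydroxy-2-[8-(methoxymethoxy)-2,2-dimethyl-2H-chromen-6-yl]acetate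
Product: 14 methyl 2-{2-formyl-3-(methoxymethoxy)-5-[(3-methylbut-2-en-1-yl)oxy]phenoxy}-2-[8-(methoxymethoxy)-2,2-dimethyl-2H-chromen-6-yl]acetate (racemic)
Conditions: PPh3, DIAD, THF, 0 °C → rt
Reagents that add atoms: none
Why: Mitsunobu etherification, for which α-hydroxy esters are good substrates and the ortho-formyl phenol of 4 is acidic enough; substitution at the benzylic carbon goes with inversion, which is without consequence for the racemate.

Step 9
Reactants: 14 methyl 2-{2-formyl-3-(methoxymethoxy)-5-[(3-methylbut-2-en-1-yl)oxy]phenoxy}-2-[8-(methoxymethoxy)-2,2-dimethyl-2H-chromen-6-yl]acetate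
Product: 15 2-{2-(hydroxymethyl)-3-(methoxymethoxy)-5-[(3-methylbut-2-en-1-yl)oxy]phenoxy}-2-[8-(methoxymethoxy)-2,2-dimethyl-2H-chromen-6-yl]ethan-1-ol (racemic)
Conditions: LiAlH4, THF, 0 °C; Rochelle salt work-up; crude diol used directly
Reagents that add atoms: none
Why: Hydride reduction of the ester and the aryl aldehyde in one operation, with aryl ethers, acetals and alkenes inert to LiAlH4 and a non-acidic work-up to protect the electron-rich benzylic alcohol.

Step 10
Reactants: 15 2-{2-(hydroxymethyl)-3-(methoxymethoxy)-5-[(3-methylbut-2-en-1-yl)oxy]phenoxy}-2-[8-(methoxymethoxy)-2,2-dimethyl-2H-chromen-6-yl]ethan-1-ol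
Product: 16 2-{2-formyl-3-(methoxymethoxy)-5-[(3-methylbut-2-en-1-yl)oxy]phenoxy}-2-[8-(methoxymethoxy)-2,2-dimethyl-2H-chromen-6-yl]acetaldehyde (racemic, configurationally labile)
Conditions: Dess–Martin periodinane (2.6 equiv), NaHCO3, CH2Cl2, 0 °C → rt; rapid filtration through a short pad, used at once
Reagents that add atoms: none
Why: Dess–Martin oxidation of both primary alcohols under buffered, base-free conditions, which should spare the acidic α-hydrogen of the new α-aryloxy aldehyde from enolisation.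

Step 11
Reactants: 16 2-{2-formyl-3-(methoxymethoxy)-5-[(3-methylbut-2-en-1-yl)oxy]phenoxy}-2-[8-(methoxymethoxy)-2,2-dimethyl-2H-chromen-6-yl]acetaldehyde
Product: 17 rac-(2R,3R)-3-hydroxy-5-(methoxymethoxy)-2-[8-(methoxymethoxy)-2,2-dimethyl-2H-chromen-6-yl]-7-[(3-methylbut-2-en-1-yl)oxy]-2,3-dihydro-4H-chromen-4-one (trans)
Conditions: 2-(pentafluorophenyl)-6,7-dihydro-5H-pyrrolo[2,1-c][1,2,4]triazol-2-ium tetrafluoroborate (20 mol%), Et3N (20 mol%), toluene, 0.01 M (slow addition of 16), rt, Ar
Reagents that add atoms: none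
Why: The triazolylidene adds reversibly to the A-ring formyl group, proton transfer gives the catalyst-bound enaminol (Breslow intermediate), and this acyl-anion equivalent at C4 attacks the tethered α-aryloxy aldehyde carbon (C3) before the carbene is expelled from the alkoxide; this is a carbene-catalysed intramolecular crossed benzoin reaction, whose closest known forms are the cyclisation of 2-(2-oxoalkoxy)benzaldehydes to 3-hydroxychroman-4-ones and of tethered dialdehydes to cyclic acyloins. Ring C closes in a 6-exo-trig mode onto the C3 carbonyl. The new C3 carbinol centre is set relative to the existing, base-labile C2 centre under substrate control, the trans-diequatorial acyloin being the thermodynamic isomer and reachable by enolisation; both centres are racemic and are erased in step 12. The step needs intramolecular C–C bond formation to win over loss of the A-ring aryloxide from an enaminol formed at the aliphatic aldehyde (internal redox), over base-mediated 5-exo aldol closure and over intermolecular benzoin coupling. High dilution and the six-membered tether answer the intermolecular path, while an electron-poor N-C6F5 triazolylidene with only catalytic tertiary amine in non-polar toluene should disfavour the ionising elimination and enolate chemistry. Which formyl group carries the carbene need not be controlled, because the acyloin of opposite regiochemistry is oxidised in step 12 to the same 3,4-dione.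

Step 12
Reactants: 17 rac-trans-3-hydroxy-5-(methoxymethoxy)-2-[8-(methoxymethoxy)-2,2-dimethyl-2H-chromen-6-yl]-7-[(3-methylbut-2-en-1-yl)oxy]-2,3-dihydro-4H-chromen-4-one
Product: 19 3-hydroxy-5-(methoxymethoxy)-2-[8-(methoxymethoxy)-2,2-dimethyl-2H-chromen-6-yl]-7-[(3-methylbut-2-en-1-yl)oxy]-4H-chromen-4-one, via chromane-3,4-dione 18 (not isolated)
Conditions: Dess–Martin periodinane (1.1 equiv), NaHCO3, CH2Cl2, 0 °C → rt
Reagents that add atoms: none
Why: Dess–Martin oxidation of the acyloin hydroxyl gives dione 18, whose C2–H is activated by the ketone, the ring oxygen and the aryl group, so it should enolise towards C2 to the conjugated flavonol and thereby remove both stereocentres.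

Step 13
Reactants: 19 3-hydroxy-5-(methoxymethoxy)-2-[8-(methoxymethoxy)-2,2-dimethyl-2H-chromen-6-yl]-7-[(3-methylbut-2-en-1-yl)oxy]-4H-chromen-4-one
Product: 21 3,7-dihydroxy-5-(methoxymethoxy)-2-[8-(methoxymethoxy)-2,2-dimethyl-2H-chromen-6-yl]-8-(2-methylbut-3-en-2-yl)-4H-chromen-4-one, via ortho-dienone 20 (not isolated)
Conditions: PhNEt2, 190 °C, degassed, sealed tube, short reaction time
Reagents that add atoms: none
Why: Aromatic Claisen rearrangement ([3,3]) of the 7-O-prenyl ether delivers the inverted allyl unit to C8 through dienone 20, which tautomerises to the phenol; C8 should be preferred over C6 because, with O5 capped and unable to chelate C4=O, the benzopyranone holds the higher π-bond order in C7–C8 and C8 is the less crowded ortho carbon.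

Step 14
Reactants: 21 3,7-dihydroxy-5-(methoxymethoxy)-2-[8-(methoxymethoxy)-2,2-dimethyl-2H-chromen-6-yl]-8-(2-methylbut-3-en-2-yl)-4H-chromen-4-one
Product: 22 Broussonol A, 3,5,7-trihydroxy-2-(8-hydroxy-2,2-dimethyl-2H-chromen-6-yl)-8-(2-methylbut-3-en-2-yl)-4H-chromen-4-one
Conditions: 3 M aq. HCl/MeOH (1:9), 45 °C
Reagents that add atoms: none
Why: Acid-catalysed acetal cleavage of both MOM ethers, with dilute acid at moderate temperature expected to spare the chromene and the 1,1-dimethylallyl alkene, whose protonation would need a secondary carbocation.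

## Compound list

1 | 2,4,6-trihydroxybenzaldehyde | O=Cc1c(O)cc(O)cc1O | starting material
2 | prenyl bromide (1-bromo-3-methylbut-2-ene) | CC(C)=CCBr | starting material
3 | 2,6-dihydroxy-4-[(3-methylbut-2-en-1-yl)oxy]benzaldehyde | O=Cc1c(O)cc(OCC=C(C)C)cc1O | intermediate
4 | 2-hydroxy-6-(methoxymethoxy)-4-[(3-methylbut-2-en-1-yl)oxy]benzaldehyde | O=Cc1c(O)cc(OCC=C(C)C)cc1OCOC | intermediate
5 | 3,4-dihydroxybenzaldehyde | O=Cc1ccc(O)c(O)c1 | starting material
6 | 3-chloro-3-methylbut-1-yne | C#CC(C)(C)Cl | starting material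
7 | 3-hydroxy-4-[(2-methylbut-3-yn-2-yl)oxy]benzaldehyde | O=Cc1ccc(OC(C)(C)C#C)c(O)c1 | intermediate
8 | 3-(methoxymethoxy)-4-[(2-methylbut-3-yn-2-yl)oxy]benzaldehyde | O=Cc1ccc(OC(C)(C)C#C)c(OCOC)c1 | intermediate
9 | 4-hydroxy-3-(methoxymethoxy)-5-(3-methylbuta-1,2-dien-1-yl)benzaldehyde (not isolated) | O=Cc1cc(OCOC)c(O)c(C=C=C(C)C)c1 | intermediate
10 | 8-(methoxymethoxy)-2,2-dimethyl-2H-chromene-6-carbaldehyde | O=Cc1cc(OCOC)c2c(c1)C=CC(C)(C)O2 | intermediate
11 | 2,2,2-tribromo-1-[8-(methoxymethoxy)-2,2-dimethyl-2H-chromen-6-yl]ethan-1-ol (racemic, not isolated) | OC(c1cc(OCOC)c2c(c1)C=CC(C)(C)O2)C(Br)(Br)Br | intermediate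
12 | 2-hydroxy-2-[8-(methoxymethoxy)-2,2-dimethyl-2H-chromen-6-yl]acetic acid (racemic) | OC(C(=O)O)c1cc(OCOC)c2c(c1)C=CC(C)(C)O2 | intermediate
13 | methyl 2-hydroxy-2-[8-(methoxymethoxy)-2,2-dimethyl-2H-chromen-6-yl]acetate (racemic) | COC(=O)C(O)c1cc(OCOC)c2c(c1)C=CC(C)(C)O2 | intermediate
14 | methyl 2-{2-formyl-3-(methoxymethoxy)-5-[(3-methylbut-2-en-1-yl)oxy]phenoxy}-2-[8-(methoxymethoxy)-2,2-dimethyl-2H-chromen-6-yl]acetate (racemic) | COC(=O)C(Oc1cc(OCC=C(C)C)cc(OCOC)c1C=O)c1cc(OCOC)c2c(c1)C=CC(C)(C)O2 | intermediate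
15 | 2-{2-(hydroxymethyl)-3-(methoxymethoxy)-5-[(3-methylbut-2-en-1-yl)oxy]phenoxy}-2-[8-(methoxymethoxy)-2,2-dimethyl-2H-chromen-6-yl]ethan-1-ol (racemic) | OCC(Oc1cc(OCC=C(C)C)cc(OCOC)c1CO)c1cc(OCOC)c2c(c1)C=CC(C)(C)O2 | intermediate
16 | 2-{2-formyl-3-(methoxymethoxy)-5-[(3-methylbut-2-en-1-yl)oxy]phenoxy}-2-[8-(methoxymethoxy)-2,2-dimethyl-2H-chromen-6-yl]acetaldehyde (racemic) | O=Cc1c(OCOC)cc(OCC=C(C)C)cc1OC(C=O)c1cc(OCOC)c2c(c1)C=CC(C)(C)O2 | intermediate
17 | rac-(2R,3R)-3-hydroxy-5-(methoxymethoxy)-2-[8-(methoxymethoxy)-2,2-dimethyl-2H-chromen-6-yl]-7-[(3-methylbut-2-en-1-yl)oxy]-2,3-dihydro-4H-chromen-4-one (trans; one enantiomer drawn) | O=C1c2c(OCOC)cc(OCC=C(C)C)cc2O[C@H](c2cc(OCOC)c3c(c2)C=CC(C)(C)O3)[C@H]1O | intermediate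
18 | 5-(methoxymethoxy)-2-[8-(methoxymethoxy)-2,2-dimethyl-2H-chromen-6-yl]-7-[(3-methylbut-2-en-1-yl)oxy]chromane-3,4-dione (racemic, not isolated) | O=C1C(=O)c2c(OCOC)cc(OCC=C(C)C)cc2OC1c1cc(OCOC)c2c(c1)C=CC(C)(C)O2 | intermediate
19 | 3-hydroxy-5-(methoxymethoxy)-2-[8-(methoxymethoxy)-2,2-dimethyl-2H-chromen-6-yl]-7-[(3-methylbut-2-en-1-yl)oxy]-4H-chromen-4-one | O=c1c(O)c(-c2cc(OCOC)c3c(c2)C=CC(C)(C)O3)oc2cc(OCC=C(C)C)cc(OCOC)c12 | intermediate
20 | 3-hydroxy-5-(methoxymethoxy)-2-[8-(methoxymethoxy)-2,2-dimethyl-2H-chromen-6-yl]-8-(2-methylbut-3-en-2-yl)-8H-chromene-4,7-dione (racemic, not isolated) | C=CC(C)(C)C1C(=O)C=C(OCOC)C2=C1OC(c1cc(OCOC)c3c(c1)C=CC(C)(C)O3)=C(O)C2=O | intermediate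
21 | 3,7-dihydroxy-5-(methoxymethoxy)-2-[8-(methoxymethoxy)-2,2-dimethyl-2H-chromen-6-yl]-8-(2-methylbut-3-en-2-yl)-4H-chromen-4-one | C=CC(C)(C)c1c(O)cc(OCOC)c2c(=O)c(O)c(-c3cc(OCOC)c4c(c3)C=CC(C)(C)O4)oc12 | intermediate
22 | Broussonol A | C=CC(C)(C)c1c(O)cc(O)c2c(=O)c(O)c(-c3cc(O)c4c(c3)C=CC(C)(C)O4)oc12 | target

## Step count and risks

Total step count: 14. Longest linear sequence: 12 steps (steps 3–14, from 3,4-dihydroxybenzaldehyde).

Steps most likely to fail:

1. Step 11. The carbene may engage the less hindered aliphatic aldehyde, and the enaminol formed there may expel the A-ring aryloxide (internal redox) faster than it attacks the di-ortho-substituted, electron-rich aryl aldehyde; base-induced enolisation and aldol closure of the aliphatic aldehyde is a second diversion. Fallback, from 16 and back at 19: the two formyl carbons are joined reductively instead. SmI2 (2.2 equiv), t-BuOH, THF, −78 °C should effect ketyl–carbonyl (pinacol) cyclisation through the same six-membered closure and give 5-(methoxymethoxy)-2-[8-(methoxymethoxy)-2,2-dimethyl-2H-chromen-6-yl]-7-[(3-methylbut-2-en-1-yl)oxy]chromane-3,4-diol F1 as a diastereomer mixture. Double oxidation of this diol (DMSO, TFAA, CH2Cl2, −78 °C, then Et3N) should lead through dione 18 to flavonol 19.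

2. Step 13. The sigmatropic shift may go to C6 instead of C8, or the newly formed ortho-(1,1-dimethylallyl)phenol may react on at 190 °C. Fallback, from 4 and back at 22: the quaternary benzylic carbon is set before ring C exists, where a chelate fixes the regiochemistry.
   - Heating 4 in PhNEt2 (180 °C) should move the prenyl group to C3, the carbon between the chelated 2-OH and the ether oxygen (the usual course for 4-allyloxy-2-hydroxyaryl carbonyl compounds). This gives, through the ortho-dienone F2, 2,4-dihydroxy-6-(methoxymethoxy)-3-(2-methylbut-3-en-2-yl)benzaldehyde F3.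
   - MOMCl/i-Pr2NEt caps the non-chelated 4-OH to give 2-hydroxy-4,6-bis(methoxymethoxy)-3-(2-methylbut-3-en-2-yl)benzaldehyde F4.
   - Because this phenol is flanked on both sides, the ether is made by SN2: 13 is converted (CBr4, PPh3, CH2Cl2, 0 °C) into methyl 2-bromo-2-[8-(methoxymethoxy)-2,2-dimethyl-2H-chromen-6-yl]acetate F5, which alkylates F4 (Cs2CO3, DMF, rt) to the α-aryloxy ester F6.
   - Steps 9–12 are then repeated in this series (LiAlH4; Dess–Martin; triazolylidene; Dess–Martin) through the diol F7, the dialdehyde F8, the 3-hydroxyflavanone F9, the chromane-3,4-dione F10 and the tris-MOM flavonol F11.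
   - The acid treatment of step 14 removes all three MOM groups from F11 to give 22.

3. Step 10. The first-formed aliphatic aldehyde may be trapped by the still free benzylic hydroxyl as a hemiacetal and over-oxidised, and the α-aryloxy aldehyde may enolise and self-condense during isolation. Fallback, from 15 and back at 16: the two oxidations are staged. Activated MnO2 (CH2Cl2, rt) should oxidise only the electron-rich benzylic alcohol, giving 2-{2-hydroxy-1-[8-(methoxymethoxy)-2,2-dimethyl-2H-chromen-6-yl]ethoxy}-6-(methoxymethoxy)-4-[(3-methylbut-2-en-1-yl)oxy]benzaldehyde F12. The remaining primary alcohol is then oxidised under Parikh–Doering conditions (SO3·pyridine, DMSO, i-Pr2NEt, 0 °C), and the washed, dried solution of 16 is taken straight into step 11.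

Further compounds
F1 | step 11 | 5-(methoxymethoxy)-2-[8-(methoxymethoxy)-2,2-dimethyl-2H-chromen-6-yl]-7-[(3-methylbut-2-en-1-yl)oxy]chromane-3,4-diol (racemic diastereomer mixture) | OC1C(O)c2c(OCOC)cc(OCC=C(C)C)cc2OC1c1cc(OCOC)c2c(c1)C=CC(C)(C)O2
F2 | step 13 | 2-hydroxy-6-(methoxymethoxy)-3-(2-methylbut-3-en-2-yl)-4-oxocyclohexa-1,5-diene-1-carbaldehyde (racemic ortho-dienone, not isolated) | O=CC1=C(O)C(C(C)(C)C=C)C(=O)C=C1OCOC
F3 | step 13 | 2,4-dihydroxy-6-(methoxymethoxy)-3-(2-methylbut-3-en-2-yl)benzaldehyde | O=Cc1c(O)c(C(C)(C)C=C)c(O)cc1OCOC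
F4 | step 13 | 2-hydroxy-4,6-bis(methoxymethoxy)-3-(2-methylbut-3-en-2-yl)benzaldehyde | O=Cc1c(O)c(C(C)(C)C=C)c(OCOC)cc1OCOC
F5 | step 13 | methyl 2-bromo-2-[8-(methoxymethoxy)-2,2-dimethyl-2H-chromen-6-yl]acetate (racemic) | COC(=O)C(Br)c1cc(OCOC)c2c(c1)C=CC(C)(C)O2
F6 | step 13 | methyl 2-[2-formyl-3,5-bis(methoxymethoxy)-6-(2-methylbut-3-en-2-yl)phenoxy]-2-[8-(methoxymethoxy)-2,2-dimethyl-2H-chromen-6-yl]acetate (racemic) | COC(=O)C(Oc1c(C=O)c(OCOC)cc(OCOC)c1C(C)(C)C=C)c1cc(OCOC)c2c(c1)C=CC(C)(C)O2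
F7 | step 13 | 2-[2-(hydroxymethyl)-3,5-bis(methoxymethoxy)-6-(2-methylbut-3-en-2-yl)phenoxy]-2-[8-(methoxymethoxy)-2,2-dimethyl-2H-chromen-6-yl]ethan-1-ol (racemic) | OCC(Oc1c(CO)c(OCOC)cc(OCOC)c1C(C)(C)C=C)c1cc(OCOC)c2c(c1)C=CC(C)(C)O2
F8 | step 13 | 2-[2-formyl-3,5-bis(methoxymethoxy)-6-(2-methylbut-3-en-2-yl)phenoxy]-2-[8-(methoxymethoxy)-2,2-dimethyl-2H-chromen-6-yl]acetaldehyde (racemic) | O=CC(Oc1c(C=O)c(OCOC)cc(OCOC)c1C(C)(C)C=C)c1cc(OCOC)c2c(c1)C=CC(C)(C)O2
F9 | step 13 | rac-trans-3-hydroxy-5,7-bis(methoxymethoxy)-2-[8-(methoxymethoxy)-2,2-dimethyl-2H-chromen-6-yl]-8-(2-methylbut-3-en-2-yl)-2,3-dihydro-4H-chromen-4-one (one enantiomer drawn) | O=C1c2c(OCOC)cc(OCOC)c(C(C)(C)C=C)c2O[C@H](c2cc(OCOC)c3c(c2)C=CC(C)(C)O3)[C@H]1O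
F10 | step 13 | 5,7-bis(methoxymethoxy)-2-[8-(methoxymethoxy)-2,2-dimethyl-2H-chromen-6-yl]-8-(2-methylbut-3-en-2-yl)chromane-3,4-dione (racemic, not isolated) | O=C1C(=O)c2c(OCOC)cc(OCOC)c(C(C)(C)C=C)c2OC1c1cc(OCOC)c2c(c1)C=CC(C)(C)O2
F11 | step 13 | 3-hydroxy-5,7-bis(methoxymethoxy)-2-[8-(methoxymethoxy)-2,2-dimethyl-2H-chromen-6-yl]-8-(2-methylbut-3-en-2-yl)-4H-chromen-4-one | C=CC(C)(C)c1c(OCOC)cc(OCOC)c2c(=O)c(O)c(-c3cc(OCOC)c4c(c3)C=CC(C)(C)O4)oc12
F12 | step 10 | 2-{2-hydroxy-1-[8-(methoxymethoxy)-2,2-dimethyl-2H-chromen-6-yl]ethoxy}-6-(methoxymethoxy)-4-[(3-methylbut-2-en-1-yl)oxy]benzaldehyde (racemic) | OCC(Oc1cc(OCC=C(C)C)cc(OCOC)c1C=O)c1cc(OCOC)c2c(c1)C=CC(C)(C)O2
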